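## Retrosynthetic overview

1. Target 22 ⇒ hydroxy diacid 18 + (R)-malic acid 19: the primary alcohol opens the O-trifluoroacetyl anhydride of 19 at C1 (last step). 18 ⇒ benzyl-protected lactone acid 17 by hydrogenolysis.
2. 17 ⇒ bicyclic acylal 15, a 2,7-dioxabicyclo[2.2.1]heptan-3-one (hydrolysis, then oxidation of C5 from the aldehyde to the acid level). 15 ⇒ cis-2-(2-bromoethyl)-1,3-dioxolan-4-one 13 by an intramolecular enolate alkylation that makes the C2–C3 bond of the oxolane ring.
3. Enabling feature (oxolan-2-one numbering O1, C2, C3, C4, C5=O): the quaternary C2 carries both the ring oxygen O1 and a carboxyl group, and the carbonyl carbon C5 sits on the same O1. At the aldehyde level C5 can therefore be the acetal carbon of a temporary 1,3-dioxolan-4-one built on O1–C2–CO2H, from which the C4–C3 arm reaches back to C2 on one face only.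
4. 13 ⇒ syn hydroxy acid 10 + 3-bromo-1,1-dimethoxypropane 11. 10 ⇒ Evans syn aldol of imide 5 with tert-butyl glyoxylate 6 (sets both C–H stereocentres). 5 ⇒ 12-hydroxydodecanoic acid 1 + oxazolidinone 3.
5. Ring order: temporary dioxolanone (step 6) → oxolane ring inside the bicycle (step 7) → dioxolanone bridge cleaved and C5 oxidised to the γ-lactone (step 8).

Key step: step 7

Remark: tert-butyl glyoxylate 6 is taken as a catalogue reagent and is distilled before use.

## Route

Step 1
Reactants: 1 12-hydroxydodecanoic acid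
Product: 2 12-(benzyloxy)dodecanoic acid
Conditions: NaH (2.2 equiv), BnBr (1.05 equiv), THF/DMF, 0 °C → rt; aq. HCl work-up
Reagents that add atoms: benzyl bromide, BrCc1ccccc1
Why: Williamson ether synthesis on the alkoxide–carboxylate dianion, in which the alkoxide is by far the better nucleophile, so benzylation should occur at the primary oxygen.

Step 2
Reactants: 2 12-(benzyloxy)dodecanoic acid; 3 (S)-4-benzyl-1,3-oxazolidin-2-one
Product: 5 (S)-4-benzyl-3-[12-(benzyloxy)dodecanoyl]-1,3-oxazolidin-2-one, via mixed pivalic anhydride 4 (not isolated)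
Conditions: t-BuCOCl, Et3N, THF, −20 °C; then 3, LiCl, −20 °C → rt
Reagents that add atoms: none
Why: Mixed-anhydride N-acylation of the oxazolidinone (LiCl/Et3N activation), in which the hindered pivaloyl carbonyl is not attacked.

Step 3
Reactants: 5 (S)-4-benzyl-3-[12-(benzyloxy)dodecanoyl]-1,3-oxazolidin-2-one; 6 tert-butyl glyoxylate
Product: 8 tert-butyl (2S,3S)-3-{[(4S)-4-benzyl-2-oxo-1,3-oxazolidin-3-yl]carbonyl}-13-(benzyloxy)-2-hydroxytridecanoate, via boron enolate 7 (not isolated)
Conditions: n-Bu2BOSO2CF3, i-Pr2NEt, CH2Cl2, −78 → 0 °C; 6, −78 → 0 °C; then pH 7 buffer, MeOH, 30% H2O2, 0 °C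
Reagents that add atoms: none
Why: Evans syn aldol: the Z-dibutylboron enolate 7 reacts through a chair Zimmerman–Traxler transition state in which the dipole-opposed (S)-auxiliary blocks one enolate face, so both new stereocentres (2S,3S) are set by the auxiliary, and the non-enolisable, highly electrophilic glyoxylate is a good acceptor.

Step 4
Reactants: 8 tert-butyl (2S,3S)-3-{[(4S)-4-benzyl-2-oxo-1,3-oxazolidin-3-yl]carbonyl}-13-(benzyloxy)-2-hydroxytridecanoate
Product: 9 4-benzyl 1-tert-butyl (2S,3S)-3-[10-(benzyloxy)decyl]-2-hydroxybutanedioate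
Conditions: BnOH, n-BuLi (gives LiOCH2Ph), THF, −20 → 0 °C; aq. NH4Cl
Reagents that add atoms: benzyl alcohol (as lithium benzyloxide), OCc1ccccc1
Why: Transesterification of the N-acyloxazolidinone by lithium benzyloxide at the exocyclic carbonyl, which should leave the tert-butyl ester and both stereocentres untouched at 0 °C and return the auxiliary.

Step 5
Reactants: 9 4-benzyl 1-tert-butyl (2S,3S)-3-[10-(benzyloxy)decyl]-2-hydroxybutanedioate
Product: 10 (2S,3S)-4-(benzyloxy)-3-[10-(benzyloxy)decyl]-2-hydroxy-4-oxobutanoic acid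
Conditions: CF3CO2H/CH2Cl2 (1:3), rt
Reagents that add atoms: none
Why: Acidolysis of the tert-butyl ester through the tert-butyl cation, conditions under which benzyl ester and benzyl ether are stable, so only the carboxyl next to the carbinol is freed.

Step 6
Reactants: 10 (2S,3S)-4-(benzyloxy)-3-[10-(benzyloxy)decyl]-2-hydroxy-4-oxobutanoic acid; 11 3-bromo-1,1-dimethoxypropane
Product: 13 benzyl (2S)-12-(benzyloxy)-2-[(2S,4S)-2-(2-bromoethyl)-5-oxo-1,3-dioxolan-4-yl]dodecanoate, via bis(trimethylsilyl) derivative 12 (not isolated)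
Conditions: Me3SiCl, Et3N, CH2Cl2, rt; filter, concentrate; then 11, Me3SiOSO2CF3 (10 mol%), CH2Cl2, −78 → −30 °C; pyridine quench
Reagents that add atoms: none
Why: Silyl triflate-catalysed (Noyori-type) transacetalization of a bis-silylated α-hydroxy acid, in which kinetic closure of the oxocarbenium ion by the silyl ester should give the 2,5-cis dioxolanone, the acetal stereocentre being set by the existing C–H stereocentre of the hydroxy acid; the minor trans isomer, which would lead to the C2 epimer, is removed by chromatography.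

Step 7
Reactants: 13 benzyl (2S)-12-(benzyloxy)-2-[(2S,4S)-2-(2-bromoethyl)-5-oxo-1,3-dioxolan-4-yl]dodecanoate
Product: 15 benzyl (2S)-12-(benzyloxy)-2-[(1S,4R)-3-oxo-2,7-dioxabicyclo[2.2.1]heptan-4-yl]dodecanoate, via lithium enolate 14 (not isolated)
Conditions: LiN(SiMe3)2 (1.1 equiv), THF/DMPU, 0.01 M, −78 → −20 °C
Reagents that add atoms: none
Why: Proposed new method: LiN(SiMe3)2 removes the ring C–H of the dioxolanone (α to the lactone carbonyl and to O1) to give the planar lithium enolate 14, and the 2-bromoethyl arm held on the acetal carbon then displaces bromide intramolecularly (SN2 C-alkylation), so that the new C2–C3 bond closes the future lactone ring inside a 2,7-dioxabicyclo[2.2.1]heptan-3-one. The closest known reaction types are the intermolecular alkylation of 1,3-dioxolan-4-one lithium enolates (self-regeneration of stereocentres) and intramolecular enolate alkylations that build bicyclo[2.2.1]heptanones; new is the delivery of the electrophile from the acetal carbon of the same ring. The oxolane ring closes in a 5-(enolexo)-exo-tet mode. The new quaternary centre is controlled solely by the acetal stereocentre, because the two-carbon arm can reach the enolate carbon only on the ring face that it occupies and the bicycle cannot exist with the other relative configuration; this gives the (R) centre and leaves the adjacent (S) C–H centre untouched. The step needs deprotonation at the ring C–H and not α to the benzyl ester (whose enolate would expel O1 by β-elimination), C- and not O-alkylation, and ring closure and not intermolecular alkylation; these should be secured by the higher acidity of the acylal-type ring C–H toward the hindered amide base at −78 °C, by the fact that O-alkylation would require a bridgehead ketene acetal, and by high dilution.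

Step 8
Reactants: 15 benzyl (2S)-12-(benzyloxy)-2-[(1S,4R)-3-oxo-2,7-dioxabicyclo[2.2.1]heptan-4-yl]dodecanoate
Product: 17 (2R)-2-[(2S)-1,12-bis(benzyloxy)-1-oxododecan-2-yl]-5-oxooxolane-2-carboxylic acid, via lactol acid 16 (not isolated)
Conditions: CrO3, H2SO4, H2O/acetone (Jones reagent), 0 °C → rt
Reagents that add atoms: water, O
Why: Aqueous acid should open the strained acylal to lactol acid 16 and chromic acid then oxidises the lactol to the γ-lactone (Jones oxidation); the quaternary centre cannot epimerise, the C–H centre α to the benzyl ester is not enolised in acid, and benzyl ether and ester tolerate the short exposure at 0 °C.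

Step 9
Reactants: 17 (2R)-2-[(2S)-1,12-bis(benzyloxy)-1-oxododecan-2-yl]-5-oxooxolane-2-carboxylic acid
Product: 18 (2R)-2-[(1S)-1-carboxy-11-hydroxyundecyl]-5-oxooxolane-2-carboxylic acid
Conditions: H2 (1 atm), 10% Pd/C, EtOAc/THF, rt
Reagents that add atoms: none
Why: Catalytic hydrogenolysis cleaves the benzyl ester and the benzyl ether in one operation and leaves lactone, acids and both stereocentres unchanged.

Step 10
Reactants: 18 (2R)-2-[(1S)-1-carboxy-11-hydroxyundecyl]-5-oxooxolane-2-carboxylic acid; 19 (R)-malic acid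
Product: 22 (2R)-2-[(1S)-1-carboxy-11-{[(2R)-3-carboxy-2-hydroxypropanoyl]oxy}undecyl]-5-oxooxolane-2-carboxylic acid, via trifluoroacetylmalic anhydride 20 (not isolated), via target trifluoroacetate 21 (not isolated)
Conditions: 19 (3 equiv), (CF3CO)2O, 0 °C → rt, evaporate to dryness; then 18, THF, rt; H2O; C18 reverse-phase chromatography
Reagents that add atoms: none
Why: Known regioselective alcoholysis of O-trifluoroacetylmalic anhydride: the carbonyl next to the acyloxy-bearing carbon (C1) is the more electrophilic one and should be opened by the primary alcohol, the free acids of 18 being much poorer nucleophiles, and the trifluoroacetate is hydrolysed on aqueous work-up, so the (R) centre of 19 is carried over unchanged.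

## Compound list

1 | 12-hydroxydodecanoic acid | OCCCCCCCCCCCC(=O)O | starting material
2 | 12-(benzyloxy)dodecanoic acid | O=C(O)CCCCCCCCCCCOCc1ccccc1 | intermediate
3 | (S)-4-benzyl-1,3-oxazolidin-2-one | O=C1N[C@@H](Cc2ccccc2)CO1 | starting material
4 | 12-(benzyloxy)dodecanoic pivalic anhydride | CC(C)(C)C(=O)OC(=O)CCCCCCCCCCCOCc1ccccc1 | intermediate
5 | (S)-4-benzyl-3-[12-(benzyloxy)dodecanoyl]-1,3-oxazolidin-2-one | O=C(CCCCCCCCCCCOCc1ccccc1)N1[C@@H](Cc2ccccc2)COC1=O | intermediate
6 | tert-butyl glyoxylate | O=CC(=O)OC(C)(C)C | starting material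
7 | Z-dibutylboron enolate of 5 | CCCCB(CCCC)O/C(=C\CCCCCCCCCCOCc1ccccc1)N1[C@@H](Cc2ccccc2)COC1=O | intermediate
8 | tert-butyl (2S,3S)-3-{[(4S)-4-benzyl-2-oxo-1,3-oxazolidin-3-yl]carbonyl}-13-(benzyloxy)-2-hydroxytridecanoate | O=C([C@@H](CCCCCCCCCCOCc1ccccc1)[C@H](O)C(=O)OC(C)(C)C)N1[C@@H](Cc2ccccc2)COC1=O | intermediate
9 | 4-benzyl 1-tert-butyl (2S,3S)-3-[10-(benzyloxy)decyl]-2-hydroxybutanedioate | CC(C)(C)OC(=O)[C@@H](O)[C@H](CCCCCCCCCCOCc1ccccc1)C(=O)OCc1ccccc1 | intermediate
10 | (2S,3S)-4-(benzyloxy)-3-[10-(benzyloxy)decyl]-2-hydroxy-4-oxobutanoic acid | OC(=O)[C@@H](O)[C@H](CCCCCCCCCCOCc1ccccc1)C(=O)OCc1ccccc1 | intermediate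
11 | 3-bromo-1,1-dimethoxypropane | COC(CCBr)OC | starting material
12 | bis(trimethylsilyl) derivative of 10 (silyl ester and silyl ether) | C[Si](C)(C)OC(=O)[C@@H](O[Si](C)(C)C)[C@H](CCCCCCCCCCOCc1ccccc1)C(=O)OCc1ccccc1 | intermediate
13 | benzyl (2S)-12-(benzyloxy)-2-[(2S,4S)-2-(2-bromoethyl)-5-oxo-1,3-dioxolan-4-yl]dodecanoate | O=C1O[C@@H](CCBr)O[C@H]1[C@H](CCCCCCCCCCOCc2ccccc2)C(=O)OCc3ccccc3 | intermediate
14 | lithium enolate of 13 | [Li+].[O-]C1=C([C@H](CCCCCCCCCCOCc2ccccc2)C(=O)OCc3ccccc3)O[C@H](CCBr)O1 | intermediate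
15 | benzyl (2S)-12-(benzyloxy)-2-[(1S,4R)-3-oxo-2,7-dioxabicyclo[2.2.1]heptan-4-yl]dodecanoate | O=C1O[C@H]2CC[C@@]1(O2)[C@H](CCCCCCCCCCOCc3ccccc3)C(=O)OCc4ccccc4 | intermediate
16 | (2R)-2-[(2S)-1,12-bis(benzyloxy)-1-oxododecan-2-yl]-5-hydroxyoxolane-2-carboxylic acid (anomer mixture) | OC(=O)[C@@]1(CCC(O)O1)[C@H](CCCCCCCCCCOCc2ccccc2)C(=O)OCc3ccccc3 | intermediate
17 | (2R)-2-[(2S)-1,12-bis(benzyloxy)-1-oxododecan-2-yl]-5-oxooxolane-2-carboxylic acid | OC(=O)[C@@]1(CCC(=O)O1)[C@H](CCCCCCCCCCOCc2ccccc2)C(=O)OCc3ccccc3 | intermediate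
18 | (2R)-2-[(1S)-1-carboxy-11-hydroxyundecyl]-5-oxooxolane-2-carboxylic acid | OC(=O)[C@@]1(CCC(=O)O1)[C@H](CCCCCCCCCCO)C(=O)O | intermediate
19 | (R)-malic acid | O[C@H](CC(=O)O)C(=O)O | starting material
20 | (3R)-2,5-dioxooxolan-3-yl trifluoroacetate | O=C1C[C@@H](OC(=O)C(F)(F)F)C(=O)O1 | intermediate
21 | O-trifluoroacetyl derivative of 22 | O=C(O)C[C@@H](OC(=O)C(F)(F)F)C(=O)OCCCCCCCCCC[C@H](C(=O)O)[C@@]1(C(=O)O)CCC(=O)O1 | intermediate
22 | (2R)-2-[(1S)-1-carboxy-11-{[(2R)-3-carboxy-2-hydroxypropanoyl]oxy}undecyl]-5-oxooxolane-2-carboxylic acid | O=C(O)C[C@@H](O)C(=O)OCCCCCCCCCC[C@H](C(=O)O)[C@@]1(C(=O)O)CCC(=O)O1 | target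

## Step count and risks

Total step count: 10. Longest linear sequence: 10 steps (1 → 22).

Steps most likely to fail:

1. Step 7 (proposed new method). The enolate may decay (self-condensation, loss of the acetal as aldehyde) faster than the strained bridged closure, or deprotonation may occur α to the benzyl ester with β-elimination of O1. The fallback uses known chemistry, sets out from 9 and comes back at 17. The carbinol centre of 9 is inverted by a Mitsunobu reaction (4-nitrobenzoic acid, PPh3, diisopropyl azodicarboxylate) to the (2R,3S) 4-nitrobenzoate F1. Methanolysis (NaN3 cat., MeOH) gives the anti hydroxy diester F2, and CF3CO2H gives the (2R,3S) hydroxy acid F3. Acetalization with pivalaldehyde (TsOH cat., pentane, removal of water) gives the cis 2-tert-butyl dioxolanone F4. Its lithium enolate (LiN(SiMe3)2, −78 °C) is alkylated by allyl bromide on the face opposite to the tert-butyl group, the classical intermolecular self-regeneration-of-stereocentres alkylation, to give the 4-allyl dioxolanone F5 with the quaternary configuration of the target. Hydroboration (9-borabicyclo[3.3.1]nonane, then buffered H2O2) gives the primary alcohol F6, Jones oxidation (CrO3, H2SO4) the carboxylic acid F7, and warm aqueous CF3CO2H removes pivalaldehyde and lactonises to 17.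

2. Step 6. Ring closure may be incompletely cis-selective, and the β-bromo oxocarbenium ion may lose HBr. The fallback sets out from 10 and comes back at 13. The bis-silyl derivative 12 is acetalized with acrolein (Me3SiOSO2CF3 cat., −78 °C), whose conjugated oxocarbenium ion cannot eliminate, to give the cis 2-vinyl dioxolanone F8. Anti-Markovnikov hydroboration (9-borabicyclo[3.3.1]nonane, then NaBO3) gives the 2-(2-hydroxyethyl) dioxolanone F9, and Appel bromination (CBr4, PPh3) gives 13.

3. Step 10. The alcohol may attack the C4 carbonyl of the anhydride, and acyl transfer to the carboxylic acids of 18 may compete, leaving regioisomeric tetra-acids that are hard to separate. The fallback sets out from 18 (partner made from 19) and comes back at 22. Both acids of 18 are benzylated (BnBr, KHCO3, DMF) to the dibenzyl ester alcohol F10, which is converted (I2, PPh3, imidazole) into the primary iodide F11. Separately, 19 is converted with 2,2-dimethoxypropane/TsOH into the acetonide acid F12, benzylated (BnBr, Et3N) to the acetonide benzyl ester F13 and hydrolysed (aq. AcOH) to (R)-malic acid 4-benzyl ester F14, in which only the C1 carboxyl is free. The cesium carboxylate of F14 (Cs2CO3, DMF) is alkylated by F11 to the tribenzyl ester F15, and hydrogenolysis (H2, Pd/C) gives 22.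

Further compounds
F1 | step 7 | 4-benzyl 1-tert-butyl (2R,3S)-3-[10-(benzyloxy)decyl]-2-[(4-nitrobenzoyl)oxy]butanedioate | CC(C)(C)OC(=O)[C@H](OC(=O)c1ccc(cc1)[N+](=O)[O-])[C@H](CCCCCCCCCCOCc1ccccc1)C(=O)OCc1ccccc1
F2 | step 7 | 4-benzyl 1-tert-butyl (2R,3S)-3-[10-(benzyloxy)decyl]-2-hydroxybutanedioate | CC(C)(C)OC(=O)[C@H](O)[C@H](CCCCCCCCCCOCc1ccccc1)C(=O)OCc1ccccc1
F3 | step 7 | (2R,3S)-4-(benzyloxy)-3-[10-(benzyloxy)decyl]-2-hydroxy-4-oxobutanoic acid | OC(=O)[C@H](O)[C@H](CCCCCCCCCCOCc1ccccc1)C(=O)OCc1ccccc1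
F4 | step 7 | benzyl (2S)-12-(benzyloxy)-2-[(2R,4R)-2-tert-butyl-5-oxo-1,3-dioxolan-4-yl]dodecanoate | O=C1O[C@H](C(C)(C)C)O[C@@H]1[C@H](CCCCCCCCCCOCc2ccccc2)C(=O)OCc3ccccc3
F5 | step 7 | benzyl (2S)-12-(benzyloxy)-2-[(2R,4R)-2-tert-butyl-5-oxo-4-(prop-2-en-1-yl)-1,3-dioxolan-4-yl]dodecanoate | O=C1O[C@H](C(C)(C)C)O[C@]1(CC=C)[C@H](CCCCCCCCCCOCc2ccccc2)C(=O)OCc3ccccc3
F6 | step 7 | benzyl (2S)-12-(benzyloxy)-2-[(2R,4R)-2-tert-butyl-4-(3-hydroxypropyl)-5-oxo-1,3-dioxolan-4-yl]dodecanoate | O=C1O[C@H](C(C)(C)C)O[C@]1(CCCO)[C@H](CCCCCCCCCCOCc2ccccc2)C(=O)OCc3ccccc3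
F7 | step 7 | 3-{(2R,4R)-4-[(2S)-1,12-bis(benzyloxy)-1-oxododecan-2-yl]-2-tert-butyl-5-oxo-1,3-dioxolan-4-yl}propanoic acid | O=C1O[C@H](C(C)(C)C)O[C@]1(CCC(=O)O)[C@H](CCCCCCCCCCOCc2ccccc2)C(=O)OCc3ccccc3
F8 | step 6 | benzyl (2S)-12-(benzyloxy)-2-[(2S,4S)-2-ethenyl-5-oxo-1,3-dioxolan-4-yl]dodecanoate | O=C1O[C@@H](C=C)O[C@H]1[C@H](CCCCCCCCCCOCc2ccccc2)C(=O)OCc3ccccc3
F9 | step 6 | benzyl (2S)-12-(benzyloxy)-2-[(2S,4S)-2-(2-hydroxyethyl)-5-oxo-1,3-dioxolan-4-yl]dodecanoate | O=C1O[C@@H](CCO)O[C@H]1[C@H](CCCCCCCCCCOCc2ccccc2)C(=O)OCc3ccccc3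
F10 | step 10 | benzyl (2R)-2-[(2S)-1-(benzyloxy)-12-hydroxy-1-oxododecan-2-yl]-5-oxooxolane-2-carboxylate | O=C(OCc1ccccc1)[C@@]1(CCC(=O)O1)[C@H](CCCCCCCCCCO)C(=O)OCc1ccccc1
F11 | step 10 | benzyl (2R)-2-[(2S)-1-(benzyloxy)-12-iodo-1-oxododecan-2-yl]-5-oxooxolane-2-carboxylate | O=C(OCc1ccccc1)[C@@]1(CCC(=O)O1)[C@H](CCCCCCCCCCI)C(=O)OCc1ccccc1
F12 | step 10 | [(4R)-2,2-dimethyl-5-oxo-1,3-dioxolan-4-yl]acetic acid | CC1(C)O[C@H](CC(=O)O)C(=O)O1
F13 | step 10 | benzyl [(4R)-2,2-dimethyl-5-oxo-1,3-dioxolan-4-yl]acetate | CC1(C)O[C@H](CC(=O)OCc2ccccc2)C(=O)O1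
F14 | step 10 | (2R)-4-(benzyloxy)-2-hydroxy-4-oxobutanoic acid | O[C@H](CC(=O)OCc1ccccc1)C(=O)O
F15 | step 10 | tribenzyl ester of 22 (benzyl esters at both core carboxyls and at the malate C4 carboxyl) | O=C(OCc1ccccc1)C[C@@H](O)C(=O)OCCCCCCCCCC[C@H](C(=O)OCc1ccccc1)[C@@]1(C(=O)OCc2ccccc2)CCC(=O)O1
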